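**Retrosynthetic overview**
1. Target 26 ⇐ O-debenzylation of 25 ⇐ C2–O ring closure of triarylethene tetraphenol 24 (chiral phosphoric acid, via the p-quinone methide tautomer).
2. 24 ⇐ aryllithium from 2-bromo-tri-O-MOM-resveratrol 3 added to deoxybenzoin 21, then MOM removal and dehydration.
3. 21 ⇐ formyl C–H insertion homologation of aldehyde 18 with aldehyde 6; 18 ⇐ C2–O ring closure of triarylethene phenol 17 (chiral N-triflylphosphoramide).
4. 17 ⇐ ortho-formylation of phenol 16 ⇐ ortho-lithiated resorcinol bis-acetal 12 added to deoxybenzoin 9 (from aldehydes 4 and 6).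
5. Ring order: the dihydrofuran of the 4-hydroxybenzofuran unit first (step 8), the dihydrofuran of the 6-hydroxy-4-styrylbenzofuran unit second (step 12); all benzene rings are bought.

Assumption: the sense of induction of the two chiral acids cannot be predicted; each step is written for the catalyst enantiomer giving the (S,S) ring, and the first run settles the choice.

Step 1
Reactants: 1 resveratrol
Product: 2 (E)-1,3-bis(methoxymethoxy)-5-{2-[4-(methoxymethoxy)phenyl]ethenyl}benzene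
Conditions: NaH (3.6 equiv), MOMCl (3.6 equiv), DMF, 0 °C → rt
Reagents that add atoms: chloromethyl methyl ether (MOMCl), COCCl
Why: Williamson-type O-alkylation of the three phenoxides; the acetal ethers tolerate organolithiums and later come off without protic acid.

Step 2
Reactants: 2 (E)-1,3-bis(methoxymethoxy)-5-{2-[4-(methoxymethoxy)phenyl]ethenyl}benzene
Product: 3 (E)-2-bromo-1,5-bis(methoxymethoxy)-3-{2-[4-(methoxymethoxy)phenyl]ethenyl}benzene
Conditions: NBS (1.0 equiv), THF, −78 → −20 °C, dark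
Reagents that add atoms: N-bromosuccinimide, O=C1CCC(=O)N1Br
Why: Electrophilic aromatic bromination of the most activated ring at C2 (para to one OMOM, ortho to the other) rather than at the hindered position between the two ethers or at the alkene.

Step 3
Reactants: 4 2,4-bis(benzyloxy)benzaldehyde; 5 p-toluenesulfonyl hydrazide; 6 3,5-bis(benzyloxy)benzaldehyde
Product: 9 1-[3,5-bis(benzyloxy)phenyl]-2-[2,4-bis(benzyloxy)phenyl]ethan-1-one, via hydrazone 7 (not isolated), via diazo compound 8 (not isolated)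
Conditions: 5 (1.05 equiv), 1,4-dioxane, 80 °C, 1 h; then 6 (1.5 equiv), K2CO3 (2.0 equiv), 110 °C
Reagents that add atoms: none
Why: Bamford–Stevens generation of the aryldiazomethane and its Roskamp-type formyl C–H insertion into 6 (addition to C=O, 1,2-hydride shift, loss of N2) put the carbonyl on the 3,5-dioxygenated ring.

Step 4
Reactants: 10 resorcinol
Product: 11 3-(methoxymethoxy)phenol
Conditions: 10 (3 equiv), NaH (1.0 equiv), MOMCl (1.0 equiv), DMF, 0 °C → rt
Reagents that add atoms: chloromethyl methyl ether (MOMCl), COCCl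
Why: Statistical Williamson mono-alkylation of excess cheap diol; unreacted resorcinol is removed by aqueous wash.

Step 5
Reactants: 11 3-(methoxymethoxy)phenol
Product: 12 1-(1-ethoxyethoxy)-3-(methoxymethoxy)benzene (racemic)
Conditions: ethyl vinyl ether (3 equiv), PPTS (5 mol %), CH2Cl2, rt
Reagents that add atoms: ethyl vinyl ether, C=COCC
Why: Acid-catalysed addition of the phenol to the vinyl ether gives an EE acetal that directs lithiation and is far more acid-labile than MOM.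

Step 6
Reactants: 12 1-(1-ethoxyethoxy)-3-(methoxymethoxy)benzene; 9 1-[3,5-bis(benzyloxy)phenyl]-2-[2,4-bis(benzyloxy)phenyl]ethan-1-one
Product: 16 2-{1-[3,5-bis(benzyloxy)phenyl]-2-[2,4-bis(benzyloxy)phenyl]ethenyl}-3-(methoxymethoxy)phenol (E/Z mixture), via aryllithium 13 (not isolated), via EE-protected carbinol 14 (not isolated), via phenolic carbinol 15 (not isolated)
Conditions: 12 (1.3 equiv), n-BuLi (1.25 equiv), THF, 0 °C, 1 h; add to 9 + LaCl3·2LiCl (1.1 equiv), THF, −78 → 0 °C; then AcOH/H2O 4:1, 50 °C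
Reagents that add atoms: none
Why: Directed ortho-metalation between the two acetal oxygens, LaCl3·2LiCl-promoted 1,2-addition to the enolisable ketone, then weak acid hydrolyses only the EE acetal and E1-dehydrates the doubly ortho-oxygenated benzylic carbinol; no stereocentre remains.

Step 7
Reactants: 16 2-{1-[3,5-bis(benzyloxy)phenyl]-2-[2,4-bis(benzyloxy)phenyl]ethenyl}-3-(methoxymethoxy)phenol
Product: 17 3-{1-[3,5-bis(benzyloxy)phenyl]-2-[2,4-bis(benzyloxy)phenyl]ethenyl}-2-hydroxy-4-(methoxymethoxy)benzaldehyde (E/Z mixture)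
Conditions: MgCl2 (2 equiv), Et3N (4 equiv), (CH2O)n (6 equiv), MeCN, 80 °C
Reagents that add atoms: paraformaldehyde (formaldehyde), C=O
Why: Magnesium phenoxide-directed ortho-formylation (Casnati–Skattebøl type) reacts only at the single free position ortho to the single free phenol, the carbon that becomes C7 of the first benzofuran.

Step 8
Reactants: 17 3-{1-[3,5-bis(benzyloxy)phenyl]-2-[2,4-bis(benzyloxy)phenyl]ethenyl}-2-hydroxy-4-(methoxymethoxy)benzaldehyde
Product: 18 (2S,3S)-2-[2,4-bis(benzyloxy)phenyl]-3-[3,5-bis(benzyloxy)phenyl]-4-(methoxymethoxy)-2,3-dihydro-1-benzofuran-7-carbaldehyde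
Conditions: 3,3'-bis(2,4,6-triisopropylphenyl)-1,1'-binaphthyl-2,2'-diyl N-triflylphosphoramide (5 mol %, the enantiomer that gives the drawn configuration), PhMe, 5 Å MS, −30 °C
Reagents that add atoms: none
Why: Proposed new method: the strong chiral acid protonates the electron-rich triarylethene at the diaryl carbon to give a 2,4-bis(benzyloxy)benzyl cation held as a contact ion pair with the chiral anion (both alkene isomers converge on it and proton transfer is reversible), the anion hydrogen-bonds the salicylaldehyde OH, and the committing 5-exo C–O bond formation sets C2 with its aryl trans to the C3 aryl while the ion pair selects the (3S) cation, the formyl group keeping its own ring from stabilising the alternative tertiary cation; the closest known reaction type is chiral Brønsted acid (phosphoramide or imidodiphosphorimidate) catalysed asymmetric intramolecular hydroalkoxylation of alkenes, not yet shown for 2-(1,2-diarylvinyl)phenols or for setting two adjacent benzylic centres.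

Step 9
Reactants: 18 (2S,3S)-2-[2,4-bis(benzyloxy)phenyl]-3-[3,5-bis(benzyloxy)phenyl]-4-(methoxymethoxy)-2,3-dihydro-1-benzofuran-7-carbaldehyde; 5 p-toluenesulfonyl hydrazide; 6 3,5-bis(benzyloxy)benzaldehyde
Product: 21 1-[3,5-bis(benzyloxy)phenyl]-2-{(2S,3S)-2-[2,4-bis(benzyloxy)phenyl]-3-[3,5-bis(benzyloxy)phenyl]-4-(methoxymethoxy)-2,3-dihydro-1-benzofuran-7-yl}ethan-1-one, via hydrazone 19 (not isolated), via diazo compound 20 (not isolated)
Conditions: 5 (1.05 equiv), 1,4-dioxane, 80 °C; then 6 (3 equiv), K2CO3 (2 equiv), 110 °C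
Reagents that add atoms: none
Why: Same Bamford–Stevens/Roskamp-type formyl C–H insertion as step 3; carbonate is far too weak a base to touch the two benzylic stereocentres.

Step 10
Reactants: 3 (E)-2-bromo-1,5-bis(methoxymethoxy)-3-{2-[4-(methoxymethoxy)phenyl]ethenyl}benzene; 21 1-[3,5-bis(benzyloxy)phenyl]-2-{(2S,3S)-2-[2,4-bis(benzyloxy)phenyl]-3-[3,5-bis(benzyloxy)phenyl]-4-(methoxymethoxy)-2,3-dihydro-1-benzofuran-7-yl}ethan-1-one
Product: 23 1-[3,5-bis(benzyloxy)phenyl]-2-{(2S,3S)-2-[2,4-bis(benzyloxy)phenyl]-3-[3,5-bis(benzyloxy)phenyl]-4-(methoxymethoxy)-2,3-dihydro-1-benzofuran-7-yl}-1-{2,4-bis(methoxymethoxy)-6-[(E)-2-(4-(methoxymethoxy)phenyl)ethenyl]phenyl}ethan-1-ol (two carbinol epimers), via aryllithium 22 (not isolated)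
Conditions: 3 (2.0 equiv), n-BuLi (2.0 equiv), THF, −78 °C; add to 21 + LaCl3·2LiCl (1.2 equiv), THF, −78 → −30 °C; sat. aq. NH4Cl
Reagents that add atoms: none
Why: Bromine–lithium exchange gives the MOM-chelated aryllithium and LaCl3·2LiCl-promoted 1,2-addition beats enolisation of the deoxybenzoin; the uncontrolled carbinol centre is erased in step 11.

Step 11
Reactants: 23 tertiary alcohol from step 10
Product: 24 4-{1-[3,5-bis(benzyloxy)phenyl]-2-[(2S,3S)-2-[2,4-bis(benzyloxy)phenyl]-3-[3,5-bis(benzyloxy)phenyl]-4-hydroxy-2,3-dihydro-1-benzofuran-7-yl]ethenyl}-5-[(E)-2-(4-hydroxyphenyl)ethenyl]benzene-1,3-diol (E/Z mixture at the new alkene)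
Conditions: TMSOTf (12 equiv), 2,2'-bipyridyl (18 equiv), CH2Cl2, 0 °C → rt; then H2O, aq. NaHCO3
Reagents that add atoms: none
Why: Silyl triflate/pyridine cleavage of the four aryl MOM acetals through pyridinium intermediates with concurrent base-assisted E1 dehydration of the tertiary benzylic alcohol; the buffered, non-protic medium avoids cation–stilbene cyclisation and premature ring closure.

Step 12
Reactants: 24 triarylethene tetraphenol from step 11
Product: 25 (2S,3S)-3-[3,5-bis(benzyloxy)phenyl]-2-{(2S,3S)-2-[2,4-bis(benzyloxy)phenyl]-3-[3,5-bis(benzyloxy)phenyl]-4-hydroxy-2,3-dihydro-1-benzofuran-7-yl}-4-[(E)-2-(4-hydroxyphenyl)ethenyl]-2,3-dihydro-1-benzofuran-6-ol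
Conditions: TRIP [3,3'-bis(2,4,6-triisopropylphenyl)-1,1'-binaphthyl-2,2'-diyl hydrogen phosphate] (10 mol %, whichever enantiomer leads to the new (2S,3S) ring), CH2Cl2/PhMe 1:1, 4 Å MS, −20 → 0 °C
Reagents that add atoms: none
Why: Proposed new method: the free hydroxyl para to the alkene lets the phosphoric acid relay a proton from that OH to C3, turning the vinylphenol into its p-quinone methide tautomer (the intermediate nature reaches by radical coupling) without a free cation next to the stilbene, and the bifunctional acid then binds the quinone methide carbonyl and the ortho phenol and delivers the ring-closing oxa-1,6-addition, trans to the C3 aryl and (2S,3S) by catalyst control because tautomerisation is reversible and C–O bond formation is the selecting step; the closest known reaction types are chiral phosphoric acid catalysed additions to quinone methides formed in situ from hydroxystyrenes and organocatalytic oxa-1,6-additions to p-quinone methides, not yet shown as a ring-closing hydroalkoxylation of a triarylethene.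

Step 13
Reactants: 25 hexabenzyl ether from step 12
Product: 26 (2S,3S)-3-(3,5-dihydroxyphenyl)-2-[(2S,3S)-2-(2,4-dihydroxyphenyl)-3-(3,5-dihydroxyphenyl)-4-hydroxy-2,3-dihydro-1-benzofuran-7-yl]-4-[(E)-2-(4-hydroxyphenyl)ethenyl]-2,3-dihydro-1-benzofuran-6-ol
Conditions: BCl3 (20 equiv), C6HMe5 (30 equiv), CH2Cl2, −78 °C; MeOH quench at −78 °C, aq. NaHCO3
Reagents that add atoms: none
Why: Lewis acid O-debenzylation with pentamethylbenzene as a non-basic benzyl cation scavenger (Friedel–Crafts capture) at −78 °C, where the boron-bound phenoxides are poor donors so the stilbene and both benzylic C–O bonds stay intact; no stereocentre is touched.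

**Compound list**
1 | resveratrol | Oc1ccc(/C=C/c2cc(O)cc(O)c2)cc1 | starting material
2 | (E)-1,3-bis(methoxymethoxy)-5-{2-[4-(methoxymethoxy)phenyl]ethenyl}benzene | COCOc1ccc(/C=C/c2cc(OCOC)cc(OCOC)c2)cc1 | intermediate
3 | (E)-2-bromo-1,5-bis(methoxymethoxy)-3-{2-[4-(methoxymethoxy)phenyl]ethenyl}benzene | COCOc1ccc(/C=C/c2cc(OCOC)cc(OCOC)c2Br)cc1 | intermediate
4 | 2,4-bis(benzyloxy)benzaldehyde | O=Cc1ccc(OCc2ccccc2)cc1OCc1ccccc1 | starting material
5 | p-toluenesulfonyl hydrazide | Cc1ccc(cc1)S(=O)(=O)NN | starting material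
6 | 3,5-bis(benzyloxy)benzaldehyde | O=Cc1cc(OCc2ccccc2)cc(OCc2ccccc2)c1 | starting material
7 | N'-[(E)-2,4-bis(benzyloxy)benzylidene]-4-methylbenzenesulfonohydrazide | Cc1ccc(cc1)S(=O)(=O)N/N=C/c1ccc(OCc2ccccc2)cc1OCc1ccccc1 | intermediate (not isolated)
8 | 2,4-bis(benzyloxy)-1-(diazomethyl)benzene | [N-]=[N+]=Cc1ccc(OCc2ccccc2)cc1OCc1ccccc1 | intermediate (not isolated)
9 | 1-[3,5-bis(benzyloxy)phenyl]-2-[2,4-bis(benzyloxy)phenyl]ethan-1-one | O=C(Cc1ccc(OCc2ccccc2)cc1OCc1ccccc1)c1cc(OCc2ccccc2)cc(OCc2ccccc2)c1 | intermediate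
10 | resorcinol | Oc1cccc(O)c1 | starting material
11 | 3-(methoxymethoxy)phenol | COCOc1cccc(O)c1 | intermediate
12 | 1-(1-ethoxyethoxy)-3-(methoxymethoxy)benzene (racemic) | CCOC(C)Oc1cccc(OCOC)c1 | intermediate
13 | [2-(1-ethoxyethoxy)-6-(methoxymethoxy)phenyl]lithium | [Li]c1c(OC(C)OCC)cccc1OCOC | intermediate (not isolated)
14 | 1-[3,5-bis(benzyloxy)phenyl]-2-[2,4-bis(benzyloxy)phenyl]-1-[2-(1-ethoxyethoxy)-6-(methoxymethoxy)phenyl]ethan-1-ol (diastereomer mixture) | CCOC(C)Oc1cccc(OCOC)c1C(O)(Cc1ccc(OCc2ccccc2)cc1OCc1ccccc1)c1cc(OCc2ccccc2)cc(OCc2ccccc2)c1 | intermediate (not isolated)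
15 | 2-{1-[3,5-bis(benzyloxy)phenyl]-2-[2,4-bis(benzyloxy)phenyl]-1-hydroxyethyl}-3-(methoxymethoxy)phenol (racemic) | COCOc1cccc(O)c1C(O)(Cc1ccc(OCc2ccccc2)cc1OCc1ccccc1)c1cc(OCc2ccccc2)cc(OCc2ccccc2)c1 | intermediate (not isolated)
16 | 2-{1-[3,5-bis(benzyloxy)phenyl]-2-[2,4-bis(benzyloxy)phenyl]ethenyl}-3-(methoxymethoxy)phenol (E/Z mixture) | COCOc1cccc(O)c1C(=Cc1ccc(OCc2ccccc2)cc1OCc1ccccc1)c1cc(OCc2ccccc2)cc(OCc2ccccc2)c1 | intermediate
17 | 3-{1-[3,5-bis(benzyloxy)phenyl]-2-[2,4-bis(benzyloxy)phenyl]ethenyl}-2-hydroxy-4-(methoxymethoxy)benzaldehyde (E/Z mixture) | COCOc1ccc(C=O)c(O)c1C(=Cc1ccc(OCc2ccccc2)cc1OCc1ccccc1)c1cc(OCc2ccccc2)cc(OCc2ccccc2)c1 | intermediate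
18 | (2S,3S)-2-[2,4-bis(benzyloxy)phenyl]-3-[3,5-bis(benzyloxy)phenyl]-4-(methoxymethoxy)-2,3-dihydro-1-benzofuran-7-carbaldehyde | O=Cc1ccc(OCOC)c2c1O[C@H](c1ccc(OCc3ccccc3)cc1OCc1ccccc1)[C@H]2c1cc(OCc2ccccc2)cc(OCc2ccccc2)c1 | intermediate
19 | (E)-tosylhydrazone of aldehyde 18 | Cc1ccc(cc1)S(=O)(=O)N/N=C/c1ccc(OCOC)c2c1O[C@H](c1ccc(OCc3ccccc3)cc1OCc1ccccc1)[C@H]2c1cc(OCc2ccccc2)cc(OCc2ccccc2)c1 | intermediate (not isolated)
20 | (2S,3S)-2-[2,4-bis(benzyloxy)phenyl]-3-[3,5-bis(benzyloxy)phenyl]-7-(diazomethyl)-4-(methoxymethoxy)-2,3-dihydro-1-benzofuran | [N-]=[N+]=Cc1ccc(OCOC)c2c1O[C@H](c1ccc(OCc3ccccc3)cc1OCc1ccccc1)[C@H]2c1cc(OCc2ccccc2)cc(OCc2ccccc2)c1 | intermediate (not isolated)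
21 | 1-[3,5-bis(benzyloxy)phenyl]-2-{(2S,3S)-2-[2,4-bis(benzyloxy)phenyl]-3-[3,5-bis(benzyloxy)phenyl]-4-(methoxymethoxy)-2,3-dihydro-1-benzofuran-7-yl}ethan-1-one | O=C(Cc1ccc(OCOC)c2c1O[C@H](c1ccc(OCc3ccccc3)cc1OCc1ccccc1)[C@H]2c1cc(OCc2ccccc2)cc(OCc2ccccc2)c1)c1cc(OCc2ccccc2)cc(OCc2ccccc2)c1 | intermediate
22 | {2,4-bis(methoxymethoxy)-6-[(E)-2-(4-(methoxymethoxy)phenyl)ethenyl]phenyl}lithium | COCOc1ccc(/C=C/c2cc(OCOC)cc(OCOC)c2[Li])cc1 | intermediate (not isolated)
23 | tertiary alcohol: 1-[3,5-bis(benzyloxy)phenyl]-2-[(2S,3S)-benzofuran-7-yl unit of 21]-1-{2,4-bis(methoxymethoxy)-6-[(E)-4-(methoxymethoxy)styryl]phenyl}ethan-1-ol (two carbinol epimers) | COCOc1ccc(/C=C/c2cc(OCOC)cc(OCOC)c2C(O)(Cc2ccc(OCOC)c3c2O[C@H](c2ccc(OCc4ccccc4)cc2OCc2ccccc2)[C@H]3c2cc(OCc3ccccc3)cc(OCc3ccccc3)c2)c2cc(OCc3ccccc3)cc(OCc3ccccc3)c2)cc1 | intermediate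
24 | 4-{1-[3,5-bis(benzyloxy)phenyl]-2-[(2S,3S)-2-[2,4-bis(benzyloxy)phenyl]-3-[3,5-bis(benzyloxy)phenyl]-4-hydroxy-2,3-dihydro-1-benzofuran-7-yl]ethenyl}-5-[(E)-2-(4-hydroxyphenyl)ethenyl]benzene-1,3-diol (E/Z mixture at the triaryl alkene) | Oc1ccc(/C=C/c2cc(O)cc(O)c2C(=Cc2ccc(O)c3c2O[C@H](c2ccc(OCc4ccccc4)cc2OCc2ccccc2)[C@H]3c2cc(OCc3ccccc3)cc(OCc3ccccc3)c2)c2cc(OCc3ccccc3)cc(OCc3ccccc3)c2)cc1 | intermediate
25 | (2S,3S)-3-[3,5-bis(benzyloxy)phenyl]-2-{(2S,3S)-2-[2,4-bis(benzyloxy)phenyl]-3-[3,5-bis(benzyloxy)phenyl]-4-hydroxy-2,3-dihydro-1-benzofuran-7-yl}-4-[(E)-2-(4-hydroxyphenyl)ethenyl]-2,3-dihydro-1-benzofuran-6-ol | Oc1ccc(/C=C/c2cc(O)cc3c2[C@H](c2cc(OCc4ccccc4)cc(OCc4ccccc4)c2)[C@@H](c2ccc(O)c4c2O[C@H](c2ccc(OCc5ccccc5)cc2OCc2ccccc2)[C@H]4c2cc(OCc4ccccc4)cc(OCc4ccccc4)c2)O3)cc1 | intermediate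
26 | (2S,3S)-3-(3,5-dihydroxyphenyl)-2-[(2S,3S)-2-(2,4-dihydroxyphenyl)-3-(3,5-dihydroxyphenyl)-4-hydroxy-2,3-dihydro-1-benzofuran-7-yl]-4-[(E)-2-(4-hydroxyphenyl)ethenyl]-2,3-dihydro-1-benzofuran-6-ol (CNP0397447.1) | Oc1ccc(/C=C/c2cc(O)cc3c2[C@H](c2cc(O)cc(O)c2)[C@@H](c2ccc(O)c4c2O[C@H](c2ccc(O)cc2O)[C@H]4c2cc(O)cc(O)c2)O3)cc1 | target

**Step count**
Total: 13 steps. Longest linear sequence: 10 steps (steps 4 to 13, from resorcinol).

**Three steps most likely to fail**

Step 8 (new ring closure 1). The acid may give low enantioselectivity or attack the MOM ether. The fallback sets out from 17 and comes back at 18. Close the ring with an achiral Brønsted acid (diphenyl phosphate 10 mol %, PhMe, 0 °C; ordinary acid-catalysed hydroalkoxylation of an electron-rich styrene by a phenol, trans by thermodynamics). This gives racemic trans material, that is 18 together with the (2R,3R)-enantiomer of aldehyde 18 F1. Resolve by preparative chiral SFC, carry 18 on and discard F1.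

Step 10 (hindered aryllithium addition to an enolisable ketone). Enolisation or steric failure is possible even with the lanthanum salt. The fallback sets out from 21 and 3 and comes back at 24. Convert 21 to the (Z)-enol triflate of ketone 21 F2 (KHMDS, PhNTf2, THF, −78 °C). Convert 3 to the pinacol boronate of the resveratrol tris-MOM ether F3 (n-BuLi, 2-isopropoxy-4,4,5,5-tetramethyl-1,3,2-dioxaborolane, THF, −78 °C). Join them by Suzuki–Miyaura coupling (Pd(OAc)2, SPhos, K3PO4, PhMe/H2O, 80 °C) to give the tetra-MOM triarylethene F4, which never passes through a tertiary cation. Then remove the MOM groups as in step 11 (TMSOTf, 2,2'-bipyridyl; H2O) to reach 24.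

Step 12 (new ring closure 2). Catalyst control over the remote, already chiral substrate may be weak, or the stilbene may interfere. The fallback sets out from 24 and comes back at 25. Close the ring without catalyst control (diphenyl phosphate 10 mol %, CH2Cl2, 0 °C; the known quinone methide closure of this compound class, trans in the new ring). This gives 25 together with the (2R,3R)-ring diastereomer of 25 F5. Because the first ring is already enantiopure these are diastereomers; separate them by preparative HPLC on an achiral phase and carry 25 on.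

Further compounds
F1 | step 8 | (2R,3R)-2-[2,4-bis(benzyloxy)phenyl]-3-[3,5-bis(benzyloxy)phenyl]-4-(methoxymethoxy)-2,3-dihydro-1-benzofuran-7-carbaldehyde | O=Cc1ccc(OCOC)c2c1O[C@@H](c1ccc(OCc3ccccc3)cc1OCc1ccccc1)[C@@H]2c1cc(OCc2ccccc2)cc(OCc2ccccc2)c1
F2 | step 10 | (Z)-1-[3,5-bis(benzyloxy)phenyl]-2-{(2S,3S)-2-[2,4-bis(benzyloxy)phenyl]-3-[3,5-bis(benzyloxy)phenyl]-4-(methoxymethoxy)-2,3-dihydro-1-benzofuran-7-yl}ethenyl trifluoromethanesulfonate | FC(F)(F)S(=O)(=O)O/C(=C\c1ccc(OCOC)c2c1O[C@H](c1ccc(OCc3ccccc3)cc1OCc1ccccc1)[C@H]2c1cc(OCc2ccccc2)cc(OCc2ccccc2)c1)c1cc(OCc2ccccc2)cc(OCc2ccccc2)c1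
F3 | step 10 | 2-{2,4-bis(methoxymethoxy)-6-[(E)-2-(4-(methoxymethoxy)phenyl)ethenyl]phenyl}-4,4,5,5-tetramethyl-1,3,2-dioxaborolane | COCOc1ccc(/C=C/c2cc(OCOC)cc(OCOC)c2B2OC(C)(C)C(C)(C)O2)cc1
F4 | step 10 | (Z)-triarylethene, the tetra-MOM ether of 24 (aryl from 3 cis to the benzofuranyl group) | COCOc1ccc(/C=C/c2cc(OCOC)cc(OCOC)c2/C(=C\c2ccc(OCOC)c3c2O[C@H](c2ccc(OCc4ccccc4)cc2OCc2ccccc2)[C@H]3c2cc(OCc3ccccc3)cc(OCc3ccccc3)c2)c2cc(OCc3ccccc3)cc(OCc3ccccc3)c2)cc1
F5 | step 12 | (2R,3R)-3-[3,5-bis(benzyloxy)phenyl]-2-{(2S,3S)-2-[2,4-bis(benzyloxy)phenyl]-3-[3,5-bis(benzyloxy)phenyl]-4-hydroxy-2,3-dihydro-1-benzofuran-7-yl}-4-[(E)-2-(4-hydroxyphenyl)ethenyl]-2,3-dihydro-1-benzofuran-6-ol | Oc1ccc(/C=C/c2cc(O)cc3c2[C@@H](c2cc(OCc4ccccc4)cc(OCc4ccccc4)c2)[C@H](c2ccc(O)c4c2O[C@H](c2ccc(OCc5ccccc5)cc2OCc2ccccc2)[C@H]4c2cc(OCc4ccccc4)cc(OCc4ccccc4)c2)O3)cc1
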